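Of the constants you can draw from the earlier runs, one is worth watching when you repeat this flask: the climb, the fraction of the Q charge that becomes X per hour after the first readings of X.

| flask | Q | Z | E | temperature | remark | time | volume of the second phase over the first |
|---|---|---|---|---|---|---|---|
| epsilon | 0.32 M (fed, over 50 min) | 0.68 M | 0.034 M | −5 °C | run made earlier |  |  |
| alpha | 0.42 M (fed, over 50 min) | 0.68 M | 0.034 M | 28 °C | run made earlier |  |  |
| zeta | 0.52 M (fed, over 50 min) | 0.68 M | 0.034 M | −5 °C | run made earlier |  |  |
| Saturday's | 0.34 M (fed, over 50 min) | 0.680 M | 0.0340 M |  | at −20 °C until 50 min, from then on at 40 °C | 8.0 h | 1.0 |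
| Monday's | 0.50 M (fed, over 50 min) | 0.680 M | 0.0340 M |  | at 40 °C throughout | 8.0 h | 1.0 |

- epsilon (time / h: X / %): 0.200: 0; 0.417: 1; 0.667: 7; 1.33: 12; 3.00: 21
- alpha (time / min: X / %): 3.00: 0; 8.00: 1; 15.0: 2; 20.0: 0; 30.0: 5
- zeta (time / h: X / %): 0.200: 0; 0.417: 0; 0.667: 6; 1.33: 12; 3.00: 26

(scatter of a reading: 1.5 percentage points)

- in the second phase: Z; everything else is in the first
- charges count per volume of the first phase; a concentration in a rate is the amount of a species over the volume of its own phase; every rate counts per litre of the first phase
- the earlier runs hold the two phases in the same ratio of volumes as the flask asked about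
- percentages count the whole charge, also what has not yet gone in

1. which one finishes higher in amount of X, in percent of the Q charged ("neither" within 2 percentage points) (Saturday's / Monday's / neither)
2. amount of X at the end, in percent of the Q charged, Saturday's
3. amount of X at the end, in percent of the Q charged, Monday's

I read the climb in the two cold runs, epsilon and zeta, between 0.667 h and 3.00 h:

climb = mean of (21% − 7%) and (26% − 6%), over 2.33 h = 0.0729 h⁻¹

This climb, the mean gain of X per hour as a fraction of the charge, is an apparent zero-order rate. As a time it is 13.7 h for the whole charge, longer than the 8.0 h asked. My first estimate runs it straight on from the mean at 3.00 h: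

X at the end = 23.5% + climb × 5.00 h = 59.9%

But those runs stood at −5 °C, and both new flasks end at 40 °C. The alpha run, at 28 °C, shows 5% at 30.0 min, while the cold runs pass that mark between 25.02 min and 40.02 min. Within a scatter of 1.5 percentage points, these readings show no clear speed-up, so I keep the climb, although the alpha readings end during the feed.

Charge is a second doubt. At 3.00 h, zeta stands 5 points above epsilon, a weak lean towards Monday's, so I make no call on the order.

The straight line is the third doubt. Epsilon's climb falls from 0.0754 h⁻¹ to 0.0539 h⁻¹, less in the later stretch. I can't compute this away, so 59.9% becomes my upper mark and 23.5% my lower one, for both flasks.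

The forecast says Saturday's, with 87% for Saturday's and 82% for Monday's, and calls this “a tentative edge for Saturday's, with wide uncertainty”. Both numbers stand above my upper mark.

Saturday's gives 25.3% and Monday's 20.4%, so Saturday's finishes higher, as the forecast said, and Monday's lands below my lower mark.

    L ⇌ Z, rate k1*([L] - [Z]/K1) per volume of the first phase (partition coefficient = 1.90, kL = 0.0130 min⁻¹)
    Q + L → X (k = 0.0550 M⁻¹ min⁻¹, Ea = 61.0 kJ mol⁻¹)
    Q + E → G (k = 0.300 M⁻¹ min⁻¹, Ea = 45.0 kJ mol⁻¹)
    L → J (k = 0.0440 min⁻¹, Ea = 70.0 kJ mol⁻¹)
    (constants at −20 °C)

Monday's gained 0.0603 h⁻¹ from the end of the feed to 2.0 h, against the cold climb of 0.0729 h⁻¹. Saturday's gained 0.00910 h⁻¹ from 4.00 h to 8.00 h, less than the cold climb. Saturday's is close to rest at 8.00 h, with 65% of its Q still there and Z at 3.95% of its own charge. At 80.0 h, Saturday's has Z at 0% of its own charge and reaches 26.2%, a further 0.90 points, and Monday's reaches 21.3%, a further 0.90 points.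

(The readings were computed with constants of no real substance; scatter was added.)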